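The unit here is the charge: the argument counts product and impurity as fractions of what went into the flask, and a dose of enzyme in charges of enzyme.

common to all: enzyme 3.7 µM; added ligand 4.9 µM; impurity 5.4 µM
- Saturday's: starting material 37 mM; the very flask that is asked about, followed so far
- Wednesday's: starting material 74 mM; run made earlier
- flask: starting material 37 mM; time 1.0 h

| run | time / min | product / % | starting material / % |
|---|---|---|---|
| Saturday's | 5.00 | 25 | 75 |
| Saturday's | 12.0 | 23 | 75 |
| Saturday's | 25.0 | 24 | 77 |
| Saturday's | 40.0 | 24 | 75 |
| Wednesday's | 2.50 | 36 | 62 |
| Wednesday's | 6.00 | 39 | 62 |
| Wednesday's | 12.0 | 41 | 57 |
| Wednesday's | 30.0 | 39 | 60 |

(readings scatter by 1.5 percentage points)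

- what is taken out of product is counted as made
- additions bring no volume worth counting

- west: at 1.0 h add starting material, 50.0% of the amount charged, then wait 20 min
- north-east: at 1.0 h take out 90% of the product then present, then wait 20 min
- south: at 1.0 h add enzyme, 100% of the amount charged, then wait 20 min
- north-west: change nothing and wait 20 min more

- product, in percent of the starting material first charged, at 1.0 h
- which option adds most product ("none" when 2 percentage points or less is all one gets) (west / north-east / south / north-west / none)
- product present, with what was taken out counted in, in percent of the starting material first charged, after west
- product present, with what was taken out counted in, in percent of the starting material first charged, after south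

Saturday's flask stands flat from 5.00 min to 40.0 min at a mean product of 24.0%. Wednesday's flask, with twice the starting material and the same enzyme and impurity, stands flat at a mean of 38.8%, which is more than Saturday's. Starting material is present in both, so the decision at 1.0 h hangs on whether any enzyme still works.

The reckoning made here takes the loss of enzyme as a fast step, finished before the first reading, with one enzyme lost to one impurity. Impurity is charged above the enzyme, so in this reckoning a part of the impurity stays over. The quantity to carry is the leftover impurity, the share of its own charge that outlives the enzyme: 31.5%.

Waiting, more starting material and taking out product add no enzyme, so this reckoning leaves Saturday's flask at 24.0% under those options. A dose of enzyme first meets the leftover impurity, which takes 45.9% of it, so 54.1% of the dose stays working. The first charge made its product within 5.00 min, while the surviving part has 20 min. At an unchanged rate that gives about 75.9% after south.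

The forecast, which differs from this reckoning on south, gives 24% now, south as best, 24% after west and 39% after south, adding “The remaining ligand or impurity could shift this”.

The flask gives 24.6% at 1.0 h, 24.6% after west and 79.0% after south, so south is best, with a gain of 54 percentage points against 0 points for west.

    starting material + enzyme → product + enzyme, rate k1*[starting material]^3*[enzyme]/(1 + ([starting material]/Kh1)^3) (0.0550 M, k = 4.30 × 10⁶ L³ mol⁻³ s⁻¹)
    enzyme + added ligand ⇌ idle complex, settled at all times (K = 84000 L mol⁻¹)
    enzyme + impurity → spent catalyst (k = 15000 L mol⁻¹ s⁻¹)

In Saturday's flask the half-life of enzyme by the step with impurity, 0.23 min at 0.293 min, is shorter than the 0.293 min by which half of the turnover is done, and 99.9% of that turnover stands complete at 6.00 min. At 60.0 min that flask holds 31% of its impurity against the reckoned 31.5%, and the neighbour charged with 0.0015 mM of enzyme, reckoned the same way at 72.2%, holds 72%.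

(All runs are simulated for substances that don't exist; noise was put on by code.)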